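**Retrosynthetic overview**
1. Target 13 ⇐ (2S)-8-prenylflavanone 10 by oxygenation of C3–H trans to the C2 aryl group, as flavanone 3-hydroxylase does.
2. 10 ⇐ 5-O-prenyl flavanone 7 by O→C8 prenyl transfer (Claisen then Cope), which also frees the 5-OH; the prenyl ether doubles as the 5-OH protecting group.
3. 7 ⇐ chalcone 6 by a catalytic enantioselective 6-endo oxa-Michael closure, as chalcone isomerase does; this sets C2.
4. 6 ⇐ acetophenone 3 + isovanillin 4 (Claisen–Schmidt); 3 ⇐ 1 + prenyl bromide 2.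
5. Rings A and B are bought; ring C is the only ring formed (step 3).

The route is written for the thiourea pseudoenantiomer, quinine- or quinidine-derived, that gives the 2S series in step 3; the sense is checked on the first run (2S flavanones give a positive Cotton effect near 330 nm and a negative one near 290 nm).

**Step 1**
Reactants: 1 1-(2,6-dihydroxy-4-methoxyphenyl)ethanone; 2 1-bromo-3-methylbut-2-ene (prenyl bromide)
Product: 3 1-[2-hydroxy-4-methoxy-6-(3-methylbut-2-enyloxy)phenyl]ethanone
Conditions: 2 (1.0 equiv), K2CO3 (1.1 equiv), acetone, 56 °C, 6 h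
Reagents that add atoms: prenyl bromide, CC(C)=CCBr
Why: Williamson etherification of a symmetric bis-phenol, so either OH gives the same ether, and the remaining OH is locked in a hydrogen bond to the ketone and alkylates much more slowly, so the mono-ether dominates.

**Step 2**
Reactants: 3 1-[2-hydroxy-4-methoxy-6-(3-methylbut-2-enyloxy)phenyl]ethanone; 4 3-hydroxy-4-methoxybenzaldehyde (isovanillin)
Product: 6 (E)-3-(3-hydroxy-4-methoxyphenyl)-1-[2-hydroxy-4-methoxy-6-(3-methylbut-2-enyloxy)phenyl]prop-2-en-1-one, via aldol adduct 5 (not isolated)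
Conditions: KOH (6 equiv, 50% aq.), EtOH, 0 °C to rt, 48 h; then cold 1 M HCl to pH 4
Reagents that add atoms: isovanillin, COc1ccc(C=O)cc1O
Why: Claisen–Schmidt condensation (aldol addition then E1cB dehydration to the E-enone) works without protection because the isovanillin phenoxide is meta to the aldehyde and not conjugated with it, and the open chalcone phenoxide is stable in strong base until cold acidification.

**Step 3**
Reactants: 6 (E)-3-(3-hydroxy-4-methoxyphenyl)-1-[2-hydroxy-4-methoxy-6-(3-methylbut-2-enyloxy)phenyl]prop-2-en-1-one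
Product: 7 (2S)-2-(3-hydroxy-4-methoxyphenyl)-7-methoxy-5-(3-methylbut-2-enyloxy)chroman-4-one
Conditions: 9-epi-quinine- or 9-epi-quinidine-derived N-[3,5-bis(trifluoromethyl)phenyl]thiourea (10 mol%, the pseudoenantiomer that delivers 2S), toluene–CH2Cl2 4:1, 0 °C, 72 h; one recrystallisation
Reagents that add atoms: none
Why: Proposed new method: a chalcone-isomerase-like 6-endo-trig oxa-Michael addition on an ester-free chalcone, in which the quinuclidine nitrogen takes the 2'-OH proton while the thiourea N–H pair binds the enone carbonyl, so the ion-paired phenoxide adds to one enantioface of the β-carbon (C2 set as S by the catalyst) and the quinuclidinium then protonates C3; the 6'-prenyloxy group twists the aroyl group out of conjugation, which should make closure fast enough at 0 °C that the retro-reaction (the racemisation path) stays slow; the closest known reaction types are the cinchona-thiourea oxa-Michael cyclisation of α-alkoxycarbonyl-activated 2'-hydroxychalcones and the cinchona-alkaloid isomerisation of plain 2'-hydroxychalcones, which gives only moderate ee, hence the recrystallisation.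

**Step 4**
Reactants: 7 (2S)-2-(3-hydroxy-4-methoxyphenyl)-7-methoxy-5-(3-methylbut-2-enyloxy)chroman-4-one
Product: 10 (2S)-5-hydroxy-2-(3-hydroxy-4-methoxyphenyl)-7-methoxy-8-(3-methylbut-2-enyl)chroman-4-one, via ortho-dienone 8 (not isolated), via para-dienone 9 (not isolated)
Conditions: Eu(fod)3 (10 mol%), CHCl3, 60 °C, sealed tube, 24 h
Reagents that add atoms: none
Why: Lewis-acid-accelerated aromatic Claisen rearrangement to C6 (C4a is blocked) followed by a Cope rearrangement that relays the allyl unit to C8 in the normal prenyl orientation (para-Claisen), then tautomerisation to the chelated 5-OH phenol; no bond at C2 is touched, so the 2S centre is carried through.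

**Step 5**
Reactants: 10 (2S)-5-hydroxy-2-(3-hydroxy-4-methoxyphenyl)-7-methoxy-8-(3-methylbut-2-enyl)chroman-4-one
Product: 13 (2R,3R)-3,5-dihydroxy-2-(3-hydroxy-4-methoxyphenyl)-7-methoxy-8-(3-methylbut-2-enyl)chroman-4-one, via tris-silyl enol ether 11 (not isolated), via siloxy epoxide 12 (not isolated)
Conditions: TMSOTf (3.5 equiv), Et3N (4 equiv), CH2Cl2, 0 °C, 1 h; volatiles off in vacuo; DMDO (1.05 equiv, acetone), CH2Cl2, −78 °C, 20 min; HCl (0.1 M, cat.), MeOH, 0 °C
Reagents that add atoms: dimethyldioxirane (DMDO), CC1(C)OO1; trimethylsilyl triflate (TMSOTf), C[Si](C)(C)OS(=O)(=O)C(F)(F)F (its silyl groups are in 11 and 12 only)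
Why: Rubottom oxidation, in which soft enolisation gives the 4-silyloxy-2H-chromene without opening ring C, the enol ether is far more nucleophilic than the trisubstituted prenyl alkene so one equivalent of DMDO at −78 °C epoxidises only C3=C4, and attack anti to the C2 aryl group sets C3 as R (2,3-trans) once acid methanolysis opens the siloxy epoxide and removes the three silyl groups.

**Compound list**
1 | 1-(2,6-dihydroxy-4-methoxyphenyl)ethanone | CC(=O)c1c(O)cc(OC)cc1O | starting material
2 | 1-bromo-3-methylbut-2-ene (prenyl bromide) | CC(C)=CCBr | starting material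
3 | 1-[2-hydroxy-4-methoxy-6-(3-methylbut-2-enyloxy)phenyl]ethanone | CC(=O)c1c(O)cc(OC)cc1OCC=C(C)C | intermediate
4 | 3-hydroxy-4-methoxybenzaldehyde (isovanillin) | COc1ccc(C=O)cc1O | starting material
5 | racemic 3-hydroxy-3-(3-hydroxy-4-methoxyphenyl)-1-[2-hydroxy-4-methoxy-6-(3-methylbut-2-enyloxy)phenyl]propan-1-one (aldol adduct) | COc1ccc(C(O)CC(=O)c2c(O)cc(OC)cc2OCC=C(C)C)cc1O | intermediate
6 | (E)-3-(3-hydroxy-4-methoxyphenyl)-1-[2-hydroxy-4-methoxy-6-(3-methylbut-2-enyloxy)phenyl]prop-2-en-1-one | COc1ccc(/C=C/C(=O)c2c(O)cc(OC)cc2OCC=C(C)C)cc1O | intermediate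
7 | (2S)-2-(3-hydroxy-4-methoxyphenyl)-7-methoxy-5-(3-methylbut-2-enyloxy)chroman-4-one | COc1ccc([C@H]2Oc3cc(OC)cc(OCC=C(C)C)c3C(=O)C2)cc1O | intermediate
8 | (2S)-2-(3-hydroxy-4-methoxyphenyl)-7-methoxy-6-(2-methylbut-3-en-2-yl)-2,3-dihydrochromene-4,5(6H)-dione (ortho-dienone, both C6 epimers) | COc1ccc([C@H]2OC3=C(C(=O)C2)C(=O)C(C(C)(C)C=C)C(OC)=C3)cc1O | intermediate
9 | (2S)-2-(3-hydroxy-4-methoxyphenyl)-7-methoxy-8-(3-methylbut-2-enyl)-2,3-dihydrochromene-4,5(8H)-dione (para-dienone, both C8 epimers) | COc1ccc([C@H]2OC3=C(C(=O)C2)C(=O)C=C(OC)C3CC=C(C)C)cc1O | intermediate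
10 | (2S)-5-hydroxy-2-(3-hydroxy-4-methoxyphenyl)-7-methoxy-8-(3-methylbut-2-enyl)chroman-4-one | COc1ccc([C@H]2Oc3c(CC=C(C)C)c(OC)cc(O)c3C(=O)C2)cc1O | intermediate
11 | (2S)-7-methoxy-2-(4-methoxy-3-trimethylsilyloxyphenyl)-8-(3-methylbut-2-enyl)-4,5-bis(trimethylsilyloxy)-2H-chromene | COc1ccc([C@H]2Oc3c(CC=C(C)C)c(OC)cc(O[Si](C)(C)C)c3C(O[Si](C)(C)C)=C2)cc1O[Si](C)(C)C | intermediate
12 | 3,4-epoxide of 11, epoxide oxygen on the face opposite the C2 aryl group, C4 bearing OSiMe3 (flavan numbering) | COc1ccc([C@H]2Oc3c(CC=C(C)C)c(OC)cc(O[Si](C)(C)C)c3[C@]4(O[Si](C)(C)C)O[C@H]24)cc1O[Si](C)(C)C | intermediate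
13 | (2R,3R)-3,5-dihydroxy-2-(3-hydroxy-4-methoxyphenyl)-7-methoxy-8-(3-methylbut-2-enyl)chroman-4-one (CNP0302743.1) | COc1ccc([C@H]2Oc3c(CC=C(C)C)c(OC)cc(O)c3C(=O)[C@@H]2O)cc1O | target

**Totals**
Total steps: 5. Longest linear sequence: 5 (1 → 3 → 6 → 7 → 10 → 13).

**Steps most likely to fail, with fallbacks**

Step 3 (enantioselective closure of an unactivated chalcone; the risk is low rate or low ee). The fallback sets out from 6 and returns at 7. Chalcone 6 is closed without stereocontrol (NaOAc, EtOH, reflux) to racemic 2-(3-hydroxy-4-methoxyphenyl)-7-methoxy-5-(3-methylbut-2-enyloxy)chroman-4-one F1. F1 is then resolved kinetically by asymmetric transfer hydrogenation with RuCl[(R,R)-TsDPEN](p-cymene), HCO2H/Et3N, EtOAc, rt, run to about 55% conversion. This catalyst's preferred hydride delivery (to give a 4R alcohol) is matched with cis-reduction of the 2R ketone, which goes to (2R,4R)-2-(3-hydroxy-4-methoxyphenyl)-7-methoxy-5-(3-methylbut-2-enyloxy)chroman-4-ol F2 and is removed by chromatography. The unreacted ketone is 7.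

Step 4 (Claisen–Cope on the chiral flavanone; the risks are stopping at the 6-(1,1-dimethylallyl) phenol and erosion of ee at 60 °C). The fallback sets out from 1 and returns at 10, putting the prenyl group on carbon before ring C exists. Compound 1 is C-prenylated with 2 (DBU, THF, 0 °C to rt) to give 1-[2,6-dihydroxy-4-methoxy-3-(3-methylbut-2-enyl)phenyl]ethanone F3. MOMCl and i-Pr2NEt (CH2Cl2, 0 °C) then cap the less hindered OH, the one flanked by H, to give 1-[2-hydroxy-6-(methoxymethoxy)-4-methoxy-3-(3-methylbut-2-enyl)phenyl]ethanone F4; this selectivity rests on sterics alone and is the weak point of the fallback. Claisen–Schmidt condensation with 4 (KOH, EtOH) gives (E)-3-(3-hydroxy-4-methoxyphenyl)-1-[2-hydroxy-6-(methoxymethoxy)-4-methoxy-3-(3-methylbut-2-enyl)phenyl]prop-2-en-1-one F5, whose only free ortho-OH sits next to the prenyl group. The step 3 catalyst of the appropriate handedness closes it to (2S)-2-(3-hydroxy-4-methoxyphenyl)-7-methoxy-5-(methoxymethoxy)-8-(3-methylbut-2-enyl)chroman-4-one F6, and HCl in MeOH at rt removes the MOM group to give 10.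

Step 5 (C3 oxygenation; the risk is DMDO attack on the prenyl alkene or incomplete silylation of the chelated 5-OH). The fallback sets out from 10 and returns at 13, using an oxidant that does not touch alkenes. Compound 10 is deprotonated three times with NaN(SiMe3)2 (3.3 equiv, THF, −78 °C) to the trisodium 3',5-diphenoxide C3-enolate of 10 F7. The 5-phenoxide makes expulsion of the ring oxygen (ring opening to the chalcone) unfavourable. F7 is oxidised at −78 °C with 3-phenyl-2-(phenylsulfonyl)oxaziridine (Davis oxaziridine) on the face anti to the C2 aryl group and quenched cold with AcOH to give 13.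

**Further compounds**
F1 | step 3 | racemic 2-(3-hydroxy-4-methoxyphenyl)-7-methoxy-5-(3-methylbut-2-enyloxy)chroman-4-one | COc1ccc(C2Oc3cc(OC)cc(OCC=C(C)C)c3C(=O)C2)cc1O
F2 | step 3 | (2R,4R)-2-(3-hydroxy-4-methoxyphenyl)-7-methoxy-5-(3-methylbut-2-enyloxy)chroman-4-ol | COc1ccc([C@@H]2Oc3cc(OC)cc(OCC=C(C)C)c3[C@H](O)C2)cc1O
F3 | step 4 | 1-[2,6-dihydroxy-4-methoxy-3-(3-methylbut-2-enyl)phenyl]ethanone | CC(=O)c1c(O)cc(OC)c(CC=C(C)C)c1O
F4 | step 4 | 1-[2-hydroxy-6-(methoxymethoxy)-4-methoxy-3-(3-methylbut-2-enyl)phenyl]ethanone | CC(=O)c1c(OCOC)cc(OC)c(CC=C(C)C)c1O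
F5 | step 4 | (E)-3-(3-hydroxy-4-methoxyphenyl)-1-[2-hydroxy-6-(methoxymethoxy)-4-methoxy-3-(3-methylbut-2-enyl)phenyl]prop-2-en-1-one | COc1ccc(/C=C/C(=O)c2c(OCOC)cc(OC)c(CC=C(C)C)c2O)cc1O
F6 | step 4 | (2S)-2-(3-hydroxy-4-methoxyphenyl)-7-methoxy-5-(methoxymethoxy)-8-(3-methylbut-2-enyl)chroman-4-one | COc1ccc([C@H]2Oc3c(CC=C(C)C)c(OC)cc(OCOC)c3C(=O)C2)cc1O
F7 | step 5 | trisodium 3',5-diphenoxide C3-enolate of 10 | COc1ccc([C@H]2Oc3c(CC=C(C)C)c(OC)cc([O-])c3C([O-])=C2)cc1[O-].[Na+].[Na+].[Na+]
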